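Tuesday's run is this same flask followed for its first minute: at 60.0 s the steady feed has brought in 33.3% of the charge, and the readings hold 26.8% starting material, 0.5% target and 0% side product.

- Tuesday's: starting material 25 mM (fed, over 3.0 min); protic impurity 7.5 mM; solid reagent 100 mM; the very flask that is asked about, followed so far
- flask: starting material 25 mM (fed, over 3.0 min); protic impurity 7.50 mM; solid reagent 100 mM; time 5.0 min

- Tuesday's (time / s: side product / %, target / %, starting material / %): 10.0: 0, 0.1, 5.4; 15.0: 0.6, 0, 8.1; 30.0: 0.1, 0.5, 14.5; 40.0: 0, 0.1, 19.1; 60.0: 0, 0.5, 26.8

(standard deviation of a reading: 0.3 percentage points)

- percentages count the starting material that a species holds: one side product counts as two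
- solid, in amounts per volume of the solution: solid reagent
- the earlier runs were read with a standard deviation of 0.3 percentage points
- at the start none of the solid reagent is in solution
- percentages count the whole charge, also what has not yet gone in

* the largest share of what was charged as starting material, at 5.0 min belongs to (starting material / side product / target)
* the largest share itself, whichever of these holds it, in percent of the starting material charged

So 6 percentage points are unseen, and I take them as starting material consumed one to one by the protic impurity. I therefore carry the free share, one minus c(protic impurity)/c(starting material), the part of the charge left once the impurity has taken its equivalent: 70.0%.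

Set against the mean starting material of that minute, half the last reading, the gap gives the impurity a pseudo-first-order half-life of 39.6 s when the free share stands in solution. That is shorter than the 2.00 min after the feed, so I count the quench as nearly over by 5.0 min.

The target reading, 0.5% with a scatter of 0.3 points, gives on the same mean a rough leak of 0.0373 min⁻¹. Charged on the free share for 5.0 min, this takes 13.1%, so I expect starting material to hold most, near 56.9%.

The forecast differs, with target at 40%, on the ground that “the protic impurity seems to quench the target as it forms”.

The flask gives starting material at 58.1%, beside 7.45% target and 5.09% side product.

    starting material + protic impurity → quenched substrate (k = 1.10 M⁻¹ s⁻¹)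
    starting material + partner → target, rate k2*[starting material]*[partner]^1.5 (k = 1.30 M⁻¹·⁵ s⁻¹)
    starting material + target → side product (k = 0.200 M⁻¹ s⁻¹)
    solid reagent ⇌ partner, rate k4*(cs4 - [partner]) while solid is left; crystals form when [partner] > cs4 (solubility = 9.30 mM, k = 0.00940 s⁻¹)

Those three together hold 70.6% of the charge in this flask, against a free share of 70.0%, with 2.0% of the impurity left. The neighbouring flask, like this one but with 1.9 mM of protic impurity, has a free share of 92.4%. At 5.0 min it holds 8.48% target, 7.61% side product and 76.4% starting material, together 92.5%.

(The runs come from a simulation for an exercise.)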